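The ten-membered ring is cut at C1–C10 (germacrane locants), inside its α-ketol C1(=O)–C10(OAc)(CH3). A hydroxyl-directed SmI2 pinacol cyclization of a keto-aldehyde closes the carbocycle as the last ring: one operation forms the C1–C10 bond and the C10 tertiary carbinol, with the free C8 hydroxyl (1,3 to C10) steering the attack. The precursor is an open chain held by two finished rings: the all-trans C6–O–C12 butyrolactone carries at C6 the cis-C4/C5 epoxide with a C1 aldehyde arm and at C7 a C8-hydroxy C10 methyl ketone arm. Nerol supplies C1–C6 and C15; one ozonolysis unveils both carbonyl groups.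

Key step: step 9

Remark: locants C1–C15 are those of the germacrane skeleton of the target (C1 ketone, C4–C5 epoxide, C6–O–C12 lactone, C8 tiglate, C10 acetate, C13 acetoxymethyl) and are used for all intermediates; stereodescriptors in names follow the SMILES.

Step 1
Reactants: 1 nerol [(2Z)-3,7-dimethylocta-2,6-dien-1-ol]
Product: 2 [(2S,3R)-3-methyl-3-(4-methylpent-3-en-1-yl)oxiran-2-yl]methanol
Conditions: Ti(OiPr)4 (cat.), L-(+)-diethyl tartrate (cat.), t-BuOOH, 4 Å MS, CH2Cl2, −20 °C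
Reagents that add atoms: tert-butyl hydroperoxide, CC(C)(C)OO
Why: Sharpless asymmetric epoxidation of the Z-trisubstituted allylic alcohol; L-(+)-tartrate should give the (2S,3R) epoxide and so set C4 and C5 under reagent control, while the remote alkene without an allylic hydroxyl stays untouched.

Step 2
Reactants: 2 [(2S,3R)-3-methyl-3-(4-methylpent-3-en-1-yl)oxiran-2-yl]methanol
Product: 3 (2R,3R)-3-methyl-3-(4-methylpent-3-en-1-yl)oxirane-2-carbaldehyde
Conditions: Dess–Martin periodinane, pyridine, CH2Cl2, 0 °C → rt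
Reagents that add atoms: none
Why: Dess–Martin oxidation of the primary epoxy alcohol under buffered conditions should give the epoxy aldehyde without touching the epoxide stereocentres.

Step 3
Reactants: 3 (2R,3R)-3-methyl-3-(4-methylpent-3-en-1-yl)oxirane-2-carbaldehyde; 4 methyl (2Z)-3-iodoprop-2-enoate
Product: 6 (5S)-5-[(2S,3R)-3-methyl-3-(4-methylpent-3-en-1-yl)oxiran-2-yl]furan-2(5H)-one, via Z-hydroxy enoate 5 (not isolated)
Conditions: CrCl2, NiCl2 (cat.), DMF, rt; aq. NH4Cl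
Reagents that add atoms: methyl (2Z)-3-iodoprop-2-enoate (4), COC(=O)/C=C\I
Why: Nozaki–Hiyama–Kishi alkenylation; Felkin–Anh attack anti to the epoxide C5–O bond should give the 5,6-anti adduct (6S), and the Z-γ-hydroxy ester lactonizes to the butenolide, which closes the C6–O–C12 ring.

Step 4
Reactants: 6 (5S)-5-[(2S,3R)-3-methyl-3-(4-methylpent-3-en-1-yl)oxiran-2-yl]furan-2(5H)-one; 7 1,3-dithiane; 8 formaldehyde (monomer from paraformaldehyde)
Product: 10 (3R,4S,5S)-4-(1,3-dithian-2-yl)-3-(hydroxymethyl)-5-[(2S,3R)-3-methyl-3-(4-methylpent-3-en-1-yl)oxiran-2-yl]oxolan-2-one, via lithium lactone enolate 9 (not isolated)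
Conditions: 7, n-BuLi, THF, −30 °C; 6, HMPA, −78 °C; CH2O, −78 → −40 °C; aq. NH4Cl
Reagents that add atoms: 2-lithio-1,3-dithiane (made in the flask from 7), [Li]C1SCCCS1; formaldehyde (8), C=O
Why: Tandem conjugate addition–aldol; the dithiane anion should add to C7 anti to the C6 substituent, and the enolate should take formaldehyde at C11 anti to the new C7 group, giving the all-trans lactone (C7, C11).

Step 5
Reactants: 10 (3R,4S,5S)-4-(1,3-dithian-2-yl)-3-(hydroxymethyl)-5-[(2S,3R)-3-methyl-3-(4-methylpent-3-en-1-yl)oxiran-2-yl]oxolan-2-one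
Product: 11 [(3R,4S,5S)-4-(1,3-dithian-2-yl)-5-[(2S,3R)-3-methyl-3-(4-methylpent-3-en-1-yl)oxiran-2-yl]-2-oxooxolan-3-yl]methyl acetate
Conditions: Ac2O, pyridine, CH2Cl2, 0 °C
Reagents that add atoms: acetic anhydride, CC(=O)OC(C)=O
Why: Acetylation of the primary alcohol installs the C13 acetate of the target; the mild base at 0 °C should not eliminate the β-acetoxy lactone.

Step 6
Reactants: 11 [(3R,4S,5S)-4-(1,3-dithian-2-yl)-5-[(2S,3R)-3-methyl-3-(4-methylpent-3-en-1-yl)oxiran-2-yl]-2-oxooxolan-3-yl]methyl acetate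
Product: 12 [(3R,4S,5S)-4-formyl-5-[(2S,3R)-3-methyl-3-(4-methylpent-3-en-1-yl)oxiran-2-yl]-2-oxooxolan-3-yl]methyl acetate
Conditions: MeI, CaCO3, MeCN/H2O (4:1), 40 °C
Reagents that add atoms: water, O
Why: Alkylative hydrolysis of the dithiane under near-neutral conditions should free the C8 aldehyde without epimerizing C7 or opening the epoxide; the aldehyde is used crude.

Step 7
Reactants: 12 [(3R,4S,5S)-4-formyl-5-[(2S,3R)-3-methyl-3-(4-methylpent-3-en-1-yl)oxiran-2-yl]-2-oxooxolan-3-yl]methyl acetate; 13 2-methylallylmagnesium chloride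
Product: 14 [(3R,4R,5S)-4-[(1S)-1-hydroxy-3-methylbut-3-en-1-yl]-5-[(2S,3R)-3-methyl-3-(4-methylpent-3-en-1-yl)oxiran-2-yl]-2-oxooxolan-3-yl]methyl acetate
Conditions: (−)-Ipc2BOMe [from (+)-α-pinene], 13, Et2O, 0 °C → rt; 12, −78 °C; pH 7 buffer, H2O2, 0 °C
Reagents that add atoms: B-(2-methylallyl)diisopinocampheylborane (made in the flask from 13 and (−)-Ipc2BOMe), C=C(C)CB([C@@H]1C[C@@H]2C[C@H]([C@H]1C)C2(C)C)[C@@H]1C[C@@H]2C[C@H]([C@H]1C)C2(C)C
Why: Brown asymmetric methallylboration through a chair transition state; the (+)-α-pinene-derived reagent should attack the Si face of the aldehyde under reagent control and set 8S, and it is not basic enough to harm the β-acyloxy aldehyde.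

Step 8
Reactants: 14 [(3R,4R,5S)-4-[(1S)-1-hydroxy-3-methylbut-3-en-1-yl]-5-[(2S,3R)-3-methyl-3-(4-methylpent-3-en-1-yl)oxiran-2-yl]-2-oxooxolan-3-yl]methyl acetate
Product: 15 [(3R,4R,5S)-4-[(1S)-1-hydroxy-3-oxobutyl]-5-[(2S,3R)-3-methyl-3-(3-oxopropyl)oxiran-2-yl]-2-oxooxolan-3-yl]methyl acetate
Conditions: O3, CH2Cl2, −78 °C; Me2S, −78 °C → rt
Reagents that add atoms: ozone, [O-][O+]=O
Why: Ozonolysis with reductive work-up should cleave the isopropylidene and the 1,1-disubstituted alkene in one operation to the C1 aldehyde and the C10 methyl ketone; no other group is ozone-sensitive and no stereocentre is touched.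

Step 9
Reactants: 15 [(3R,4R,5S)-4-[(1S)-1-hydroxy-3-oxobutyl]-5-[(2S,3R)-3-methyl-3-(3-oxopropyl)oxiran-2-yl]-2-oxooxolan-3-yl]methyl acetate
Product: 17 (1S,4R,5S,6S,7R,8S,10R,11R)-13-acetoxy-4,5-epoxy-1,8,10-trihydroxygermacran-12,6-olide, via samarium ketyl 16 (not isolated)
Conditions: SmI2 (3 equiv), THF, high dilution (slow addition of 15), −78 → 0 °C; pH 7 buffer
Reagents that add atoms: none
Why: SmI2 transfers one electron to the aldehyde, and the C1 ketyl, held on a samarium(III) centre that the free C8 hydroxyl and the C10 carbonyl oxygen chelate in a six-membered ring, adds to C10; a second electron transfer and protonation on work-up give the samarium-bridged 1,2-diol. The closest known reaction type is the SmI2-mediated intramolecular aldehyde–ketone pinacol coupling, here in the hydroxyl-directed mode of SmI2 reactions of β-hydroxy ketones. The ten-membered carbocycle closes by C1–C10 bond formation in a 10-exo-trig addition to the C10=O group. C10 is controlled by the C8 stereocentre: the forming ring should span the two equatorial positions (C7 and C1) of the chelate chair with the methyl group axial, so that O10 ends syn to O8 (10R); C1 is set cis to O10 by the samarium diolate and is removed in step 11. The step needs ring closure to win over intermolecular pinacol coupling and simple aldehyde reduction, which high dilution, slow addition and the absence of a proton donor should secure, helped by the cis-epoxide and the trans-lactone that hold C5–C7 in a turn. Lactone, acetate and the isolated epoxide should be inert to SmI2 in THF without HMPA.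

Step 10
Reactants: 17 (1S,4R,5S,6S,7R,8S,10R,11R)-13-acetoxy-4,5-epoxy-1,8,10-trihydroxygermacran-12,6-olide; 18 tigloyl chloride [(2E)-2-methylbut-2-enoyl chloride]
Product: 19 (1S,4R,5S,6S,7R,8S,10R,11R)-13-acetoxy-4,5-epoxy-1,10-dihydroxy-8-[(2E)-2-methylbut-2-enoyloxy]germacran-12,6-olide
Conditions: 18 (1.1 equiv), pyridine, DMAP (cat.), CH2Cl2, −20 → 0 °C
Reagents that add atoms: tigloyl chloride (18), C/C=C(\C)C(Cl)=O
Why: DMAP-catalysed acylation should select the C8 hydroxyl, because the C1 carbinol is neopentylic and hydrogen-bonded in the 1,2-diol and the C10 hydroxyl is tertiary; no stereocentre is touched.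

Step 11
Reactants: 19 (1S,4R,5S,6S,7R,8S,10R,11R)-13-acetoxy-4,5-epoxy-1,10-dihydroxy-8-[(2E)-2-methylbut-2-enoyloxy]germacran-12,6-olide
Product: 20 (4R,5S,6S,7R,8S,10R,11R)-13-acetoxy-4,5-epoxy-10-hydroxy-8-[(2E)-2-methylbut-2-enoyloxy]-1-oxogermacran-12,6-olide
Conditions: IBX, DMSO/THF, rt
Reagents that add atoms: none
Why: IBX oxidation of the only remaining secondary carbinol should give the α-ketol without cleaving the C1–C10 bond of the 1,2-diol, and it removes the C1 stereocentre.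

Step 12
Reactants: 20 (4R,5S,6S,7R,8S,10R,11R)-13-acetoxy-4,5-epoxy-10-hydroxy-8-[(2E)-2-methylbut-2-enoyloxy]-1-oxogermacran-12,6-olide
Product: 21 (4R,5S,6S,7R,8S,10R,11R)-10,13-diacetoxy-4,5-epoxy-8-[(2E)-2-methylbut-2-enoyloxy]-1-oxogermacran-12,6-olide (target)
Conditions: Ac2O, DMAP, pyridine, CH2Cl2, rt
Reagents that add atoms: acetic anhydride, CC(=O)OC(C)=O
Why: DMAP-catalysed acetylation of the tertiary α-ketol hydroxyl, the only free OH left, should complete the target without touching a stereocentre.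

Compound list
1 | nerol, (2Z)-3,7-dimethylocta-2,6-dien-1-ol | CC(C)=CCC/C(C)=C\CO | starting material
2 | [(2S,3R)-3-methyl-3-(4-methylpent-3-en-1-yl)oxiran-2-yl]methanol | CC(C)=CCC[C@@]1(C)O[C@H]1CO | intermediate
3 | (2R,3R)-3-methyl-3-(4-methylpent-3-en-1-yl)oxirane-2-carbaldehyde | CC(C)=CCC[C@@]1(C)O[C@H]1C=O | intermediate
4 | methyl (2Z)-3-iodoprop-2-enoate | COC(=O)/C=C\I | starting material
5 | methyl (2Z,4S)-4-hydroxy-4-[(2S,3R)-3-methyl-3-(4-methylpent-3-en-1-yl)oxiran-2-yl]but-2-enoate (not isolated) | CC(C)=CCC[C@@]1(C)O[C@H]1[C@@H](O)/C=C\C(=O)OC | intermediate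
6 | (5S)-5-[(2S,3R)-3-methyl-3-(4-methylpent-3-en-1-yl)oxiran-2-yl]furan-2(5H)-one | CC(C)=CCC[C@@]1(C)O[C@H]1[C@H]1OC(=O)C=C1 | intermediate
7 | 1,3-dithiane | C1CSCSC1 | starting material
8 | formaldehyde | C=O | starting material
9 | lithium enolate of the C7-dithianyl lactone (not isolated) | CC(C)=CCC[C@@]1(C)O[C@H]1[C@H]1OC([O-])=C[C@@H]1C1SCCCS1.[Li+] | intermediate
10 | (3R,4S,5S)-4-(1,3-dithian-2-yl)-3-(hydroxymethyl)-5-[(2S,3R)-3-methyl-3-(4-methylpent-3-en-1-yl)oxiran-2-yl]oxolan-2-one | CC(C)=CCC[C@@]1(C)O[C@H]1[C@H]1OC(=O)[C@@H](CO)[C@@H]1C1SCCCS1 | intermediate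
11 | [(3R,4S,5S)-4-(1,3-dithian-2-yl)-5-[(2S,3R)-3-methyl-3-(4-methylpent-3-en-1-yl)oxiran-2-yl]-2-oxooxolan-3-yl]methyl acetate | CC(C)=CCC[C@@]1(C)O[C@H]1[C@H]1OC(=O)[C@@H](COC(C)=O)[C@@H]1C1SCCCS1 | intermediate
12 | [(3R,4S,5S)-4-formyl-5-[(2S,3R)-3-methyl-3-(4-methylpent-3-en-1-yl)oxiran-2-yl]-2-oxooxolan-3-yl]methyl acetate | CC(C)=CCC[C@@]1(C)O[C@H]1[C@H]1OC(=O)[C@@H](COC(C)=O)[C@@H]1C=O | intermediate
13 | 2-methylallylmagnesium chloride | C=C(C)C[Mg]Cl | starting material
14 | [(3R,4R,5S)-4-[(1S)-1-hydroxy-3-methylbut-3-en-1-yl]-5-[(2S,3R)-3-methyl-3-(4-methylpent-3-en-1-yl)oxiran-2-yl]-2-oxooxolan-3-yl]methyl acetate | CC(C)=CCC[C@@]1(C)O[C@H]1[C@H]1OC(=O)[C@@H](COC(C)=O)[C@@H]1[C@@H](O)CC(C)=C | intermediate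
15 | [(3R,4R,5S)-4-[(1S)-1-hydroxy-3-oxobutyl]-5-[(2S,3R)-3-methyl-3-(3-oxopropyl)oxiran-2-yl]-2-oxooxolan-3-yl]methyl acetate | O=CCC[C@@]1(C)O[C@H]1[C@H]1OC(=O)[C@@H](COC(C)=O)[C@@H]1[C@@H](O)CC(C)=O | intermediate
16 | samarium(III) ketyl of the C1 aldehyde of 15 (not isolated) | [O-][CH]CC[C@@]1(C)O[C@H]1[C@H]1OC(=O)[C@@H](COC(C)=O)[C@@H]1[C@@H](O)CC(C)=O.[Sm+3].[I-].[I-] | intermediate
17 | (1S,4R,5S,6S,7R,8S,10R,11R)-13-acetoxy-4,5-epoxy-1,8,10-trihydroxygermacran-12,6-olide | O[C@H]1C[C@@](C)(O)[C@@H](O)CC[C@@]2(C)O[C@H]2[C@H]2OC(=O)[C@@H](COC(C)=O)[C@@H]21 | intermediate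
18 | tigloyl chloride, (2E)-2-methylbut-2-enoyl chloride | C/C=C(\C)C(Cl)=O | starting material
19 | (1S,4R,5S,6S,7R,8S,10R,11R)-13-acetoxy-4,5-epoxy-1,10-dihydroxy-8-[(2E)-2-methylbut-2-enoyloxy]germacran-12,6-olide | C/C=C(\C)C(=O)O[C@H]1C[C@@](C)(O)[C@@H](O)CC[C@@]2(C)O[C@H]2[C@H]2OC(=O)[C@@H](COC(C)=O)[C@@H]21 | intermediate
20 | (4R,5S,6S,7R,8S,10R,11R)-13-acetoxy-4,5-epoxy-10-hydroxy-8-[(2E)-2-methylbut-2-enoyloxy]-1-oxogermacran-12,6-olide | C/C=C(\C)C(=O)O[C@H]1C[C@@](C)(O)C(=O)CC[C@@]2(C)O[C@H]2[C@H]2OC(=O)[C@@H](COC(C)=O)[C@@H]21 | intermediate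
21 | (4R,5S,6S,7R,8S,10R,11R)-10,13-diacetoxy-4,5-epoxy-8-[(2E)-2-methylbut-2-enoyloxy]-1-oxogermacran-12,6-olide | C/C=C(\C)C(=O)O[C@H]1C[C@@](C)(OC(C)=O)C(=O)CC[C@@]2(C)O[C@H]2[C@H]2OC(=O)[C@@H](COC(C)=O)[C@@H]21 | target

Total step count: 12. Longest linear sequence: 12 steps (nerol 1 → 21).

Steps most likely to fail

1. Step 9 (key step). What may go wrong: the ketyl may add to the other face of the chelated C10 carbonyl (1,3-anti instead of 1,3-syn induction from C8), and intermolecular pinacol coupling may compete with the slow closure of the ten-membered ring. The fallback addresses only the sense of induction: the C8 carbinol becomes a temporary control element that is erased and reset. From aldehyde 12, methallylation with the enantiomeric borane [from (+)-Ipc2BOMe] gives the 8R homoallylic alcohol F1, and ozonolysis as in step 8 gives the 8R keto-aldehyde F2. The SmI2 cyclization, now relying on 1,3-anti induction, gives the 8R,10R triol F3. IBX oxidizes both secondary carbinols to the 1,8-dioxo-10-hydroxy lactone F4. Narasaka–Prasad reduction (Et2BOMe, NaBH4, THF/MeOH, −78 °C) of the C8 ketone through the six-membered boron chelate of the C10 hydroxyl gives the 8S-hydroxy α-ketol F5 (1,3-syn), and tigloylation as in step 10 returns to 20.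

2. Step 4. What may go wrong: deprotonation of the butenolide at C6 next to the epoxide (with epoxide opening) or 1,2-addition may compete with conjugate addition, and trapping of the enolate by formaldehyde may be incomplete. The fallback uses radical instead of carbanion chemistry. From butenolide 6, benzophenone-sensitized photoaddition of 1,3-dioxolane (hν 350 nm, 1,3-dioxolane as solvent) adds the masked formyl radical to C7 anti to the C6 substituent and gives the dioxolanyl lactone F6. LDA (THF, −78 °C) followed by monomeric formaldehyde gives the trans hydroxymethyl lactone F7, and Ac2O/pyridine gives the acetate F8. Acetal cleavage (LiBF4, wet MeCN) returns to aldehyde 12.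

3. Step 3. What may go wrong: poor Felkin–Anh facial selectivity at C6, or opening of the trisubstituted epoxide by Lewis-acidic chromium salts. The fallback sets C6 under reagent control. From aldehyde 3, Zn–ProPhenol-catalysed addition of methyl propiolate (Me2Zn, toluene, with the ligand enantiomer that directs the alkynylzinc to the Si face) gives the hydroxy ynoate F9. Lindlar semihydrogenation gives the Z-hydroxy enoate 5, which lactonizes and rejoins the route at 6.

Further compounds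
F1 | step 9 | [(3R,4R,5S)-4-[(1R)-1-hydroxy-3-methylbut-3-en-1-yl]-5-[(2S,3R)-3-methyl-3-(4-methylpent-3-en-1-yl)oxiran-2-yl]-2-oxooxolan-3-yl]methyl acetate | CC(C)=CCC[C@@]1(C)O[C@H]1[C@H]1OC(=O)[C@@H](COC(C)=O)[C@@H]1[C@H](O)CC(C)=C
F2 | step 9 | [(3R,4R,5S)-4-[(1R)-1-hydroxy-3-oxobutyl]-5-[(2S,3R)-3-methyl-3-(3-oxopropyl)oxiran-2-yl]-2-oxooxolan-3-yl]methyl acetate | O=CCC[C@@]1(C)O[C@H]1[C@H]1OC(=O)[C@@H](COC(C)=O)[C@@H]1[C@H](O)CC(C)=O
F3 | step 9 | (1S,4R,5S,6S,7R,8R,10R,11R)-13-acetoxy-4,5-epoxy-1,8,10-trihydroxygermacran-12,6-olide | O[C@@H]1C[C@@](C)(O)[C@@H](O)CC[C@@]2(C)O[C@H]2[C@H]2OC(=O)[C@@H](COC(C)=O)[C@@H]21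
F4 | step 9 | (4R,5S,6S,7S,10R,11R)-13-acetoxy-4,5-epoxy-10-hydroxy-1,8-dioxogermacran-12,6-olide | O=C1C[C@@](C)(O)C(=O)CC[C@@]2(C)O[C@H]2[C@H]2OC(=O)[C@@H](COC(C)=O)[C@@H]21
F5 | step 9 | (4R,5S,6S,7R,8S,10R,11R)-13-acetoxy-4,5-epoxy-8,10-dihydroxy-1-oxogermacran-12,6-olide | O[C@H]1C[C@@](C)(O)C(=O)CC[C@@]2(C)O[C@H]2[C@H]2OC(=O)[C@@H](COC(C)=O)[C@@H]21
F6 | step 4 | (4S,5S)-4-(1,3-dioxolan-2-yl)-5-[(2S,3R)-3-methyl-3-(4-methylpent-3-en-1-yl)oxiran-2-yl]oxolan-2-one | CC(C)=CCC[C@@]1(C)O[C@H]1[C@H]1OC(=O)C[C@@H]1C1OCCO1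
F7 | step 4 | (3R,4S,5S)-4-(1,3-dioxolan-2-yl)-3-(hydroxymethyl)-5-[(2S,3R)-3-methyl-3-(4-methylpent-3-en-1-yl)oxiran-2-yl]oxolan-2-one | CC(C)=CCC[C@@]1(C)O[C@H]1[C@H]1OC(=O)[C@@H](CO)[C@@H]1C1OCCO1
F8 | step 4 | [(3R,4S,5S)-4-(1,3-dioxolan-2-yl)-5-[(2S,3R)-3-methyl-3-(4-methylpent-3-en-1-yl)oxiran-2-yl]-2-oxooxolan-3-yl]methyl acetate | CC(C)=CCC[C@@]1(C)O[C@H]1[C@H]1OC(=O)[C@@H](COC(C)=O)[C@@H]1C1OCCO1
F9 | step 3 | methyl (4S)-4-hydroxy-4-[(2S,3R)-3-methyl-3-(4-methylpent-3-en-1-yl)oxiran-2-yl]but-2-ynoate | CC(C)=CCC[C@@]1(C)O[C@H]1[C@@H](O)C#CC(=O)OC
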